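**Strategy.** Everything rests on closing ring C at C3=C4. C4 is bonded to aromatic C4a and C3 to the stereogenic C2, which hangs on O1; a vinyl group on C4a and the vinyl of an O1-bound (S)-1-phenylallyl ether are therefore joined by ring-closing olefin metathesis, which forms ring C and the (2S)-2-phenyl-2H-chromene in one operation and leaves C4 benzylic for oxidation to the flavanone carbonyl. The metathesis precursor is the (S)-1-phenylallyl ether of an ortho-vinylphenol that already carries the C6 pyronylmethyl arm, with the other three hydroxyls as methoxymethyl ethers; its stereocentre is set one step earlier by iridium-catalysed branched allylic etherification of an electron-rich aryloxide. The C8 acyl group is added last.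

Key step: step 10

Assumption: the (Sa,S,S) enantiomer of the binaphthyl bis(1-phenylethyl)phosphoramidite is taken to deliver the (S)-ether in step 9; if the sense of induction proves opposite, its antipode is used with no other change.

**Step 1**
Reactants: 1 pentan-3-one
Product: 2 trimethyl(pent-2-en-3-yloxy)silane (E/Z mixture)
Conditions: Me3SiOTf, Et3N, CH2Cl2, 0 °C
Reagents that add atoms: trimethylsilyl trifluoromethanesulfonate, C[Si](C)(C)OS(=O)(=O)C(F)(F)F
Why: Silyl enol ether formation by soft enolisation of a symmetrical ketone can give only one regioisomer, and the alkene geometry disappears later in the pyrone.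

**Step 2**
Reactants: 2 trimethyl(pent-2-en-3-yloxy)silane; 3 malonyl dichloride
Product: 5 6-ethyl-4-hydroxy-5-methyl-2H-pyran-2-one, via 4-methyl-3,5-dioxoheptanoyl chloride 4 (not isolated)
Conditions: Et2O, −78 °C → rt
Reagents that add atoms: none
Why: Acylative pyrone annulation of a silyl enol ether: the enol carbon is acylated by one acid chloride with loss of Me3SiCl, and the enol oxygen closes the lactone on the second, the dione tautomerising to the 4-hydroxy-2-pyrone.

**Step 3**
Reactants: 6 2,4,6-trihydroxybenzaldehyde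
Product: 7 2,6-dihydroxy-4-[(triisopropylsilyl)oxy]benzaldehyde
Conditions: i-Pr3SiCl (1.0 equiv), imidazole, DMF, −20 → 0 °C
Reagents that add atoms: chlorotriisopropylsilane, CC(C)[Si](Cl)(C(C)C)C(C)C
Why: Regioselective silylation: the para hydroxyl is the most acidic and the only one neither hydrogen-bonded to nor crowded by the formyl group, so one equivalent of a bulky silyl chloride should stop at the 4-O-ether.

**Step 4**
Reactants: 7 2,6-dihydroxy-4-[(triisopropylsilyl)oxy]benzaldehyde; 5 6-ethyl-4-hydroxy-5-methyl-2H-pyran-2-one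
Product: 9 3-{2,6-dihydroxy-4-[(triisopropylsilyl)oxy]benzyl}-6-ethyl-4-hydroxy-5-methyl-2H-pyran-2-one, via benzylidenepyrandione 8 (not isolated)
Conditions: Hantzsch ester (diethyl 2,6-dimethyl-1,4-dihydropyridine-3,5-dicarboxylate), L-proline (20 mol %), CH2Cl2, rt
Reagents that add atoms: none
Why: Three-component reductive alkylation (proline-mediated Knoevenagel condensation, then Hantzsch-ester transfer hydrogenation of the electrophilic benzylidene) turns the formyl carbon into the methylene bridge and intercepts the alkylidene before a second pyrone can add.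

**Step 5**
Reactants: 9 3-{2,6-dihydroxy-4-[(triisopropylsilyl)oxy]benzyl}-6-ethyl-4-hydroxy-5-methyl-2H-pyran-2-one
Product: 10 3-{2,6-bis(methoxymethoxy)-4-[(triisopropylsilyl)oxy]benzyl}-6-ethyl-4-(methoxymethoxy)-5-methyl-2H-pyran-2-one
Conditions: MeOCH2Cl (3.6 equiv), i-Pr2NEt, CH2Cl2, 0 °C → rt
Reagents that add atoms: chloromethyl methyl ether, COCCl
Why: O-Alkylation of the two phenols and the acidic pyrone enol with a hard electrophile (methoxymethyl protection, expected at O4 of the pyrone) gives ether-type protection, which allows a free aryloxide in step 9 and an acid-only deprotection at the end.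

**Step 6**
Reactants: 10 3-{2,6-bis(methoxymethoxy)-4-[(triisopropylsilyl)oxy]benzyl}-6-ethyl-4-(methoxymethoxy)-5-methyl-2H-pyran-2-one
Product: 11 6-ethyl-3-[4-hydroxy-2,6-bis(methoxymethoxy)benzyl]-4-(methoxymethoxy)-5-methyl-2H-pyran-2-one
Conditions: Bu4NF, AcOH, THF, 0 °C → rt
Reagents that add atoms: none
Why: Buffered fluoride desilylation of the aryl silyl ether frees the one phenol that becomes O1 and leaves the three acetals untouched.

**Step 7**
Reactants: 11 6-ethyl-3-[4-hydroxy-2,6-bis(methoxymethoxy)benzyl]-4-(methoxymethoxy)-5-methyl-2H-pyran-2-one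
Product: 12 6-ethyl-3-[4-hydroxy-3-iodo-2,6-bis(methoxymethoxy)benzyl]-4-(methoxymethoxy)-5-methyl-2H-pyran-2-one
Conditions: N-iodosuccinimide (1.0 equiv), CH2Cl2, −40 → 0 °C
Reagents that add atoms: N-iodosuccinimide, O=C1CCC(=O)N1I
Why: Electrophilic aromatic iodination ortho to the free phenol; the two open positions are equivalent by symmetry and the first iodine lowers the reactivity of the ring, so one equivalent at low temperature should stop at the mono-iodide.

**Step 8**
Reactants: 12 6-ethyl-3-[4-hydroxy-3-iodo-2,6-bis(methoxymethoxy)benzyl]-4-(methoxymethoxy)-5-methyl-2H-pyran-2-one; 13 potassium vinyltrifluoroborate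
Product: 14 6-ethyl-3-[4-hydroxy-2,6-bis(methoxymethoxy)-3-vinylbenzyl]-4-(methoxymethoxy)-5-methyl-2H-pyran-2-one
Conditions: PdCl2(dppf)·CH2Cl2 (5 mol %), Cs2CO3 (3 equiv), THF/H2O (9:1), 70 °C
Reagents that add atoms: none
Why: Suzuki–Miyaura coupling of the aryl iodide with the vinyltrifluoroborate installs the C4a vinyl group while the molecule is still achiral, so zerovalent palladium never meets the allylic ether, and 4-alkoxy-2-pyrones tolerate aqueous carbonate.

**Step 9**
Reactants: 14 6-ethyl-3-[4-hydroxy-2,6-bis(methoxymethoxy)-3-vinylbenzyl]-4-(methoxymethoxy)-5-methyl-2H-pyran-2-one; 15 (E)-cinnamyl methyl carbonate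
Product: 17 3,5-bis(methoxymethoxy)-4-{[6-ethyl-4-(methoxymethoxy)-5-methyl-2-oxo-2H-pyran-3-yl]methyl}-2-vinylphenyl (1S)-1-phenylprop-2-enyl ether, via lithium aryloxide 16 (not isolated)
Conditions: LiN(SiMe3)2 (1.0 equiv), THF, 0 °C; then [Ir(cod)Cl]2 (2 mol %), (Sa,S,S)-O,O'-(1,1'-binaphthalene-2,2'-diyl) N,N-bis(1-phenylethyl)phosphoramidite (4 mol %, pre-activated with n-PrNH2), 15 (1.2 equiv), THF, rt → 40 °C
Reagents that add atoms: none
Why: Iridium-catalysed asymmetric allylic etherification: the aryloxide attacks the phenyl-bearing terminus of the cinnamyl–iridium intermediate on the face left open by the cyclometalated phosphoramidite, which gives the branched ether and sets the future C2 as S, and the electron-rich aryloxide is too poor a leaving group for the ether to re-ionise.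

**Step 10**
Reactants: 17 3,5-bis(methoxymethoxy)-4-{[6-ethyl-4-(methoxymethoxy)-5-methyl-2-oxo-2H-pyran-3-yl]methyl}-2-vinylphenyl (1S)-1-phenylprop-2-enyl ether
Product: 18 (2S)-6-{[6-ethyl-4-(methoxymethoxy)-5-methyl-2-oxo-2H-pyran-3-yl]methyl}-5,7-bis(methoxymethoxy)-2-phenyl-2H-chromene
Conditions: second-generation Grubbs catalyst (5 mol %), 1,4-benzoquinone (10 mol %), degassed CH2Cl2 (0.01 M), 35 °C, dark, short reaction time
Reagents that add atoms: none
Why: Ring-closing olefin metathesis: the ruthenium alkylidene engages one terminal alkene, adds across the other through a ruthenacyclobutane and expels ethene, so the only new bond is C3=C4. The closest known reaction type is the metathesis of ortho-vinylaryl allyl ethers to 2-substituted 2H-chromenes. Ring C closes as a six-membered ring by joining the two vinyl groups carried on C4a and O1, the ring enforcing the cis alkene. No stereocentre is formed; C2 sits next to the new alkene but takes no part in bond making or breaking, so the S configuration from step 9 is carried through. The step needs chemoselectivity for the two monosubstituted alkenes, which the inert tetrasubstituted pyrone alkenes secure, and it needs the allylic double bond to stay in place, for which benzoquinone intercepts ruthenium hydrides. Running warm and not hot, briefly and in the dark should keep the electron-rich chromene from opening to its quinone-methide valence isomer.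

**Step 11**
Reactants: 18 (2S)-6-{[6-ethyl-4-(methoxymethoxy)-5-methyl-2-oxo-2H-pyran-3-yl]methyl}-5,7-bis(methoxymethoxy)-2-phenyl-2H-chromene
Product: 20 (2S)-6-{[6-ethyl-4-(methoxymethoxy)-5-methyl-2-oxo-2H-pyran-3-yl]methyl}-5,7-bis(methoxymethoxy)-2-phenylchroman-4-one, via flavan-4-ol 19 (not isolated)
Conditions: Co(acac)2 (20 mol %), PhSiH3, O2 (1 atm), THF/i-PrOH, 0 °C → rt; then Dess–Martin periodinane, pyridine, CH2Cl2, 0 °C → rt
Reagents that add atoms: dioxygen, O=O
Why: Mukaiyama hydration (cobalt-hydride hydrogen-atom transfer to C3 gives the benzylic C4 radical, which O2 traps) followed by Dess–Martin oxidation of the crude epimeric carbinols places the ketone at C4 only, with C2 untouched and the fully substituted pyrone alkenes unreactive.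

**Step 12**
Reactants: 20 (2S)-6-{[6-ethyl-4-(methoxymethoxy)-5-methyl-2-oxo-2H-pyran-3-yl]methyl}-5,7-bis(methoxymethoxy)-2-phenylchroman-4-one
Product: 21 (2S)-6-{[6-ethyl-4-(methoxymethoxy)-5-methyl-2-oxo-2H-pyran-3-yl]methyl}-8-iodo-5,7-bis(methoxymethoxy)-2-phenylchroman-4-one
Conditions: N-iodosuccinimide, CF3CO2H (10 mol %), MeCN, 0 °C → rt
Reagents that add atoms: N-iodosuccinimide, O=C1CCC(=O)N1I
Why: Electrophilic aromatic iodination at C8, the only free position of ring A and activated by O1 and O7 (ortho) and O5 (para), under non-basic conditions that cannot open ring C.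

**Step 13**
Reactants: 22 2-methylprop-1-enylmagnesium bromide (THF solution)
Product: 23 tributyl(2-methylprop-1-enyl)stannane
Conditions: Bu3SnCl, THF, 0 °C → rt
Reagents that add atoms: tributyltin chloride, CCCC[Sn](Cl)(CCCC)CCCC
Why: Transmetalation of an alkenyl Grignard reagent to tin (nucleophilic substitution at tin) gives the alkenylstannane.

**Step 14**
Reactants: 21 (2S)-6-{[6-ethyl-4-(methoxymethoxy)-5-methyl-2-oxo-2H-pyran-3-yl]methyl}-8-iodo-5,7-bis(methoxymethoxy)-2-phenylchroman-4-one; 23 tributyl(2-methylprop-1-enyl)stannane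
Product: 24 (2S)-6-{[6-ethyl-4-(methoxymethoxy)-5-methyl-2-oxo-2H-pyran-3-yl]methyl}-5,7-bis(methoxymethoxy)-8-(3-methylbut-2-enoyl)-2-phenylchroman-4-one
Conditions: Pd2(dba)3 (5 mol %), AsPh3 (20 mol %), CO (3 atm), 1,4-dioxane, 70 °C
Reagents that add atoms: carbon monoxide, [C-]#[O+]
Why: Carbonylative Stille coupling (oxidative addition of the C8 iodide to zerovalent palladium, CO insertion, transfer of the 2-methylprop-1-enyl group from tin) builds the 3-methylbut-2-enoyl ketone under neutral conditions that spare C2 and the pyrone.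

**Step 15**
Reactants: 24 (2S)-6-{[6-ethyl-4-(methoxymethoxy)-5-methyl-2-oxo-2H-pyran-3-yl]methyl}-5,7-bis(methoxymethoxy)-8-(3-methylbut-2-enoyl)-2-phenylchroman-4-one
Product: 25 (2S)-6-[(6-ethyl-4-hydroxy-5-methyl-2-oxo-2H-pyran-3-yl)methyl]-5,7-dihydroxy-8-(3-methylbut-2-enoyl)-2-phenylchroman-4-one (target)
Conditions: HCl in MeOH (1.25 M), CH2Cl2, 0 °C → rt
Reagents that add atoms: none
Why: Acid-catalysed acetal cleavage (methoxymethyl removal) frees the pyrone enol and the two phenols, each now ortho to a carbonyl, without base, so that neither retro-oxa-Michael opening of ring C (loss of the C2 configuration) nor base-induced cyclisation of the enone onto the C7 hydroxyl should occur.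

**Compound list**

1 | pentan-3-one | CCC(=O)CC | starting material
2 | trimethyl(pent-2-en-3-yloxy)silane (E/Z mixture) | CC=C(CC)O[Si](C)(C)C | intermediate
3 | malonyl dichloride | O=C(Cl)CC(=O)Cl | starting material
4 | 4-methyl-3,5-dioxoheptanoyl chloride | CCC(=O)C(C)C(=O)CC(=O)Cl | intermediate
5 | 6-ethyl-4-hydroxy-5-methyl-2H-pyran-2-one | CCc1oc(=O)cc(O)c1C | intermediate
6 | 2,4,6-trihydroxybenzaldehyde | O=Cc1c(O)cc(O)cc1O | starting material
7 | 2,6-dihydroxy-4-[(triisopropylsilyl)oxy]benzaldehyde | O=Cc1c(O)cc(O[Si](C(C)C)(C(C)C)C(C)C)cc1O | intermediate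
8 | 3-{2,6-dihydroxy-4-[(triisopropylsilyl)oxy]benzylidene}-6-ethyl-5-methyl-2H-pyran-2,4(3H)-dione | CCC1=C(C)C(=O)C(=Cc2c(O)cc(O[Si](C(C)C)(C(C)C)C(C)C)cc2O)C(=O)O1 | intermediate
9 | 3-{2,6-dihydroxy-4-[(triisopropylsilyl)oxy]benzyl}-6-ethyl-4-hydroxy-5-methyl-2H-pyran-2-one | CCc1oc(=O)c(Cc2c(O)cc(O[Si](C(C)C)(C(C)C)C(C)C)cc2O)c(O)c1C | intermediate
10 | 3-{2,6-bis(methoxymethoxy)-4-[(triisopropylsilyl)oxy]benzyl}-6-ethyl-4-(methoxymethoxy)-5-methyl-2H-pyran-2-one | CCc1oc(=O)c(Cc2c(OCOC)cc(O[Si](C(C)C)(C(C)C)C(C)C)cc2OCOC)c(OCOC)c1C | intermediate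
11 | 6-ethyl-3-[4-hydroxy-2,6-bis(methoxymethoxy)benzyl]-4-(methoxymethoxy)-5-methyl-2H-pyran-2-one | CCc1oc(=O)c(Cc2c(OCOC)cc(O)cc2OCOC)c(OCOC)c1C | intermediate
12 | 6-ethyl-3-[4-hydroxy-3-iodo-2,6-bis(methoxymethoxy)benzyl]-4-(methoxymethoxy)-5-methyl-2H-pyran-2-one | CCc1oc(=O)c(Cc2c(OCOC)cc(O)c(I)c2OCOC)c(OCOC)c1C | intermediate
13 | potassium vinyltrifluoroborate | [K+].C=C[B-](F)(F)F | starting material
14 | 6-ethyl-3-[4-hydroxy-2,6-bis(methoxymethoxy)-3-vinylbenzyl]-4-(methoxymethoxy)-5-methyl-2H-pyran-2-one | CCc1oc(=O)c(Cc2c(OCOC)cc(O)c(C=C)c2OCOC)c(OCOC)c1C | intermediate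
15 | (E)-cinnamyl methyl carbonate | COC(=O)OC/C=C/c1ccccc1 | starting material
16 | lithium 3,5-bis(methoxymethoxy)-4-{[6-ethyl-4-(methoxymethoxy)-5-methyl-2-oxo-2H-pyran-3-yl]methyl}-2-vinylphenolate | CCc1oc(=O)c(Cc2c(OCOC)cc([O-])c(C=C)c2OCOC)c(OCOC)c1C.[Li+] | intermediate
17 | 3,5-bis(methoxymethoxy)-4-{[6-ethyl-4-(methoxymethoxy)-5-methyl-2-oxo-2H-pyran-3-yl]methyl}-2-vinylphenyl (1S)-1-phenylprop-2-enyl ether | CCc1oc(=O)c(Cc2c(OCOC)cc(O[C@@H](C=C)c3ccccc3)c(C=C)c2OCOC)c(OCOC)c1C | intermediate
18 | (2S)-6-{[6-ethyl-4-(methoxymethoxy)-5-methyl-2-oxo-2H-pyran-3-yl]methyl}-5,7-bis(methoxymethoxy)-2-phenyl-2H-chromene | CCc1oc(=O)c(Cc2c(OCOC)cc3c(c2OCOC)C=C[C@@H](c2ccccc2)O3)c(OCOC)c1C | intermediate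
19 | (2S)-6-{[6-ethyl-4-(methoxymethoxy)-5-methyl-2-oxo-2H-pyran-3-yl]methyl}-5,7-bis(methoxymethoxy)-2-phenylchroman-4-ol (mixture of C4 epimers) | CCc1oc(=O)c(Cc2c(OCOC)cc3c(c2OCOC)C(O)C[C@@H](c2ccccc2)O3)c(OCOC)c1C | intermediate
20 | (2S)-6-{[6-ethyl-4-(methoxymethoxy)-5-methyl-2-oxo-2H-pyran-3-yl]methyl}-5,7-bis(methoxymethoxy)-2-phenylchroman-4-one | CCc1oc(=O)c(Cc2c(OCOC)cc3c(c2OCOC)C(=O)C[C@@H](c2ccccc2)O3)c(OCOC)c1C | intermediate
21 | (2S)-6-{[6-ethyl-4-(methoxymethoxy)-5-methyl-2-oxo-2H-pyran-3-yl]methyl}-8-iodo-5,7-bis(methoxymethoxy)-2-phenylchroman-4-one | CCc1oc(=O)c(Cc2c(OCOC)c(I)c3c(c2OCOC)C(=O)C[C@@H](c2ccccc2)O3)c(OCOC)c1C | intermediate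
22 | 2-methylprop-1-enylmagnesium bromide | CC(C)=C[Mg]Br | starting material
23 | tributyl(2-methylprop-1-enyl)stannane | CC(C)=C[Sn](CCCC)(CCCC)CCCC | intermediate
24 | (2S)-6-{[6-ethyl-4-(methoxymethoxy)-5-methyl-2-oxo-2H-pyran-3-yl]methyl}-5,7-bis(methoxymethoxy)-8-(3-methylbut-2-enoyl)-2-phenylchroman-4-one | CCc1oc(=O)c(Cc2c(OCOC)c(C(=O)C=C(C)C)c3c(c2OCOC)C(=O)C[C@@H](c2ccccc2)O3)c(OCOC)c1C | intermediate
25 | (2S)-6-[(6-ethyl-4-hydroxy-5-methyl-2-oxo-2H-pyran-3-yl)methyl]-5,7-dihydroxy-8-(3-methylbut-2-enoyl)-2-phenylchroman-4-one | CCc1oc(=O)c(Cc2c(O)c(C(=O)C=C(C)C)c3c(c2O)C(=O)C[C@@H](c2ccccc2)O3)c(O)c1C | target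

**Step count**

Total: 15 steps. Longest linear sequence: 13 steps (steps 1, 2, 4 to 12, 14 and 15).

**Steps most likely to fail**

Step 10 (key step). Ruthenium hydride formed as the catalyst decays may move the allylic double bond into conjugation with the ether oxygen before the ring closes. The ortho-alkoxystyrene may also hold the catalyst as a chelated benzylidene, so that a slow reaction gives the electron-rich chromene time to open and reclose at C2 with loss of optical purity. The fallback builds ring C by conjugate addition instead of metathesis. It sets out from iodophenol 12: Stille coupling with tributyl(1-ethoxyvinyl)stannane (Pd(PPh3)4, toluene, 90 °C) should give the enol ether 3-[3-(1-ethoxyvinyl)-4-hydroxy-2,6-bis(methoxymethoxy)benzyl]-6-ethyl-4-(methoxymethoxy)-5-methyl-2H-pyran-2-one F1, which a cold, dilute acidic work-up hydrolyses to the ortho-hydroxyacetophenone 3-[3-acetyl-4-hydroxy-2,6-bis(methoxymethoxy)benzyl]-6-ethyl-4-(methoxymethoxy)-5-methyl-2H-pyran-2-one F2. Condensation with N,N-dimethylformamide dimethyl acetal gives the enaminone 3-{3-[(E)-3-(dimethylamino)prop-2-enoyl]-4-hydroxy-2,6-bis(methoxymethoxy)benzyl}-6-ethyl-4-(methoxymethoxy)-5-methyl-2H-pyran-2-one F3, and brief mild acid closes it with loss of dimethylamine to the chromone 6-{[6-ethyl-4-(methoxymethoxy)-5-methyl-2-oxo-2H-pyran-3-yl]methyl}-5,7-bis(methoxymethoxy)-4H-chromen-4-one F4. Enantioselective conjugate addition of phenylboronic acid (Pd(OCOCF3)2 with a chiral tert-butyl pyridine-oxazoline ligand, the enantiomer chosen for 2S) then gives flavanone 20, where the route is rejoined.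

Step 14. Transfer of the trisubstituted alkenyl group from tin to the crowded acylpalladium may be slow, so that reduction of the iodide or direct coupling without uptake of CO takes over. The fallback makes the C8–carbon bond without carbon monoxide. It sets out from iodide 21: Sonogashira coupling with 2-methylbut-3-yn-2-ol (PdCl2(PPh3)2, CuI, Et3N, THF, rt) should give the propargylic alcohol (2S)-6-{[6-ethyl-4-(methoxymethoxy)-5-methyl-2-oxo-2H-pyran-3-yl]methyl}-8-(3-hydroxy-3-methylbut-1-ynyl)-5,7-bis(methoxymethoxy)-2-phenylchroman-4-one F5. Gold-catalysed Meyer–Schuster rearrangement (Ph3PAuNTf2, MeOH as additive, toluene, rt) then shifts the hydroxyl to the aryl-bound alkyne carbon and gives enone 24, where the route is rejoined.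

Step 9. Competing attack through the ortho carbon of the electron-rich aryloxide, leakage to the linear cinnamyl ether or incomplete facial control would lower the yield or the optical purity of the ether. The fallback sets the stereocentre by substitution with inversion instead of by catalysis. Commercial racemic 1-phenylprop-2-en-1-ol is resolved by lipase-catalysed acetylation (Candida antarctica lipase B, vinyl acetate), which by the usual preference for 1-arylalkanols should acylate the R enantiomer and give (R)-1-phenylprop-2-enyl acetate F6. Methanolysis (K2CO3, MeOH) gives (R)-1-phenylprop-2-en-1-ol F7. Mitsunobu reaction of phenol 14 with this alcohol (PPh3, diisopropyl azodicarboxylate, toluene, 0 °C) gives ether 17 with inversion, where the route is rejoined.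

**Further compounds**

F1 | step 10 | 3-[3-(1-ethoxyvinyl)-4-hydroxy-2,6-bis(methoxymethoxy)benzyl]-6-ethyl-4-(methoxymethoxy)-5-methyl-2H-pyran-2-one | CCc1oc(=O)c(Cc2c(OCOC)cc(O)c(C(=C)OCC)c2OCOC)c(OCOC)c1C
F2 | step 10 | 3-[3-acetyl-4-hydroxy-2,6-bis(methoxymethoxy)benzyl]-6-ethyl-4-(methoxymethoxy)-5-methyl-2H-pyran-2-one | CCc1oc(=O)c(Cc2c(OCOC)cc(O)c(C(C)=O)c2OCOC)c(OCOC)c1C
F3 | step 10 | 3-{3-[(E)-3-(dimethylamino)prop-2-enoyl]-4-hydroxy-2,6-bis(methoxymethoxy)benzyl}-6-ethyl-4-(methoxymethoxy)-5-methyl-2H-pyran-2-one | CCc1oc(=O)c(Cc2c(OCOC)cc(O)c(C(=O)/C=C/N(C)C)c2OCOC)c(OCOC)c1C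
F4 | step 10 | 6-{[6-ethyl-4-(methoxymethoxy)-5-methyl-2-oxo-2H-pyran-3-yl]methyl}-5,7-bis(methoxymethoxy)-4H-chromen-4-one | CCc1oc(=O)c(Cc2c(OCOC)cc3occc(=O)c3c2OCOC)c(OCOC)c1C
F5 | step 14 | (2S)-6-{[6-ethyl-4-(methoxymethoxy)-5-methyl-2-oxo-2H-pyran-3-yl]methyl}-8-(3-hydroxy-3-methylbut-1-ynyl)-5,7-bis(methoxymethoxy)-2-phenylchroman-4-one | CCc1oc(=O)c(Cc2c(OCOC)c(C#CC(C)(C)O)c3c(c2OCOC)C(=O)C[C@@H](c2ccccc2)O3)c(OCOC)c1C
F6 | step 9 | (R)-1-phenylprop-2-enyl acetate | CC(=O)O[C@H](C=C)c1ccccc1
F7 | step 9 | (R)-1-phenylprop-2-en-1-ol | O[C@H](C=C)c1ccccc1
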